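The time allowed is 15 d, and I measure everything against it in powers of ten.

| flask | L | remark | time |
|---|---|---|---|
| south-east | 2.8 M | run made earlier |  |
| flask | 2.0 M |  | 15 d |

- south-east (time / d: L / %, J / %, E / %): 1.67: 38.6, 34.6, 18.4; 4.00: 0, 61.5, 35.9; 5.00: 1.5, 60.6, 33.2; 8.00: 0, 63.0, 32.0; 10.0: 1.0, 63.1, 34.8

(readings scatter by 1 percentage point)

- as a solid, counted per litre of solution: L
- at the start none of L is in solution
- what has only dissolved of L counts as not reacted
- the reaction counts as stopped when no species that holds the L changes by six tenths of a point or more over the second half of the time

- at 15 d, what has stopped the reaction, if anything has (for what has run out or reacted, a solid counts together with what of it has only dissolved) (forward and back rates have come level / all of L has reacted / it is still moving)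
- part of the L that has turned into other species by 15 d (what has only dissolved does not count)
- how much J there is at 15 d, in percent of the L charged
- how much E there is at 15 d, in percent of the L charged

1. First rung, the solid. In the south-east run 61.4% of L has gone after 1.67 d. A first-order fall from there leaves 10.2% at 4.00 d, but the reading is 0%. So I take a straight, zero-order fall at 1.03 M d⁻¹.

2. Dividing the flask's charge of L by that rate gives 1.94 d: the clearing time, if the flask's solid goes as fast. For the south-east run it gives 2.72 d, earlier than the empty reading at 4.00 d.

3. Next rung, the time allowed. It stands 0.888 powers of ten above the flask's clearing time.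

4. Last rung, the plateau. In the south-east run J rises 1.6 percentage points between 4.00 d and 10.0 d, against a scatter of 1 point per reading. Even taken as real, that drift needs 237 d to turn J over, 1.20 powers of ten above the time allowed.

5. So I expect the flask's L to be consumed early, with J and E near the south-east run's last readings, 63.1% and 34.8%.

6. The forecast says all of L has reacted, conversion 99.5%, J 62% and E 34%; of the flask at its lower charge it writes “it should finish at least as fast”. Its J and E lie below the south-east run's last readings.

7. The flask gives all of L has reacted, conversion 100%, J 62.8% and E 34.1%.

    Z → E (k = 0.00119 min⁻¹)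
    Z → J (k = 0.00219 min⁻¹)
    Z → X (k = 1.10 × 10⁻⁴ min⁻¹)
    X ⇌ Q (K = 49.9, k = 0.00243 min⁻¹)
    X → D (k = 0.00218 min⁻¹)
    X ⇌ G (K = 0.440, k = 6.65 × 10⁻⁴ min⁻¹)
    L ⇌ Z, rate k7*(cs7 - [Z]) while solid is left; crystals form when [Z] > cs7 (solubility = 0.630 M, k = 0.00168 min⁻¹)

At 1.50 d my straight line leaves 22.8% of L, and the flask holds less, 19.5%. The flask's answer for E stays within 5 points down to at least 1.88 d, close to my clearing time. The neighbouring flask has 0.80 M of L with all else held, so at the same rate its clearing time is 0.777 d and its margin 1.29 powers of ten. At 15.0 d it holds 0% of its L, J 62.8% and E 34.1%.

(The earlier runs and the new flask were computed on assumed constants; scatter was added.)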